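The target is cut at the C9–C12 bond into a dienyl triflate (left half) and a vinyl perhydrobenzoxepinone (right half), joined last by B-alkyl Suzuki coupling. Everything rests on making ring B of the left half by an enantioselective Diels–Alder reaction: an acyclic (E)-2-methyl enal (C5=C10) adds to a 1-siloxy-2-methylbutadiene (C6–C9), forming C5–C6 and C9–C10 at once. The (E) geometry of the dienophile becomes the trans C5–H/C10–CH3 ring fusion at the new quaternary C10. Ring A is then closed around C5–C10 by aldol condensation, and the C9 oxygen is turned into the C6=C7–C8=C9 dienyl triflate. The right half comes from an epoxide-opening cascade.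

Key step: step 4

Remarks on the chemistry
- Atom labels: the left half is numbered C1–C10 as in a drimane (C3 carbinol, C4 gem-dimethyl, C5 ring-fusion CH, C6=C7, C8(CH3)=C9, C10 quaternary). The rest is labelled C12–C23 (there is no C11): C12 and C13 are the ethylene linker (C9–C12), C14–C19 the cyclohexane, and C18–O–C23(CH3)2–C22(=O)–C21–C20–C19 the oxepane.
- Assumption: the (S)-prolinol-derived oxazaborolidine is taken to expose the enal face that gives the drawn 5α-H/10β-CH3 adduct; if the sense is the opposite, its enantiomer is used.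
- The C9 epimer drawn for 9–12 is the endo adduct; the exo epimer converges at 13. The minor (1Z) isomer of diene 8 does not react.

Step 1
Reactants: 1 4-(2-methylprop-1-en-1-yl)morpholine; 2 acetyl chloride
Product: 4 2,2-dimethyl-3-oxobutanal, via iminium chloride 3 (not isolated)
Conditions: AcCl, Et2O, 0 °C to rt; then H2O, rt
Reagents that add atoms: water, O
Why: Enamine C-acylation (Stork-type) at the fully substituted β-carbon gives an iminium salt that cannot tautomerise and should hydrolyse to the β-keto aldehyde, which is non-enolisable between the carbonyls.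

Step 2
Reactants: 4 2,2-dimethyl-3-oxobutanal; 5 2-(triphenylphosphoranylidene)propanal
Product: 6 (2E)-2,4,4-trimethyl-5-oxohex-2-enal
Conditions: toluene, 90 °C
Reagents that add atoms: none
Why: The Wittig reaction of a formyl-stabilised ylide is E-selective and attacks the aldehyde in preference to the hindered methyl ketone, setting the (E) C5=C10 geometry that later encodes the trans ring fusion.

Step 3
Reactants: 7 (2E)-2-methylbut-2-enal
Product: 8 (1E)-2-methyl-1-(triisopropylsilyloxy)buta-1,3-diene
Conditions: i-Pr3SiOTf, Et3N, Et2O, 0 °C to rt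
Reagents that add atoms: triisopropylsilyl triflate, CC(C)[Si](OS(=O)(=O)C(F)(F)F)(C(C)C)C(C)C
Why: O-silylation with γ-deprotonation (silyl dienol ether formation) should give the 1-siloxydiene, mainly as the reactive (1E) isomer.

Step 4
Reactants: 6 (2E)-2,4,4-trimethyl-5-oxohex-2-enal; 8 (1E)-2-methyl-1-(triisopropylsilyloxy)buta-1,3-diene
Product: 9 cyclohexene adduct 1-formyl-1,3-dimethyl-6-(2-methyl-3-oxobutan-2-yl)-2-(triisopropylsilyloxy)cyclohex-3-ene (target numbering: C10 β-CH3/α-CHO; C5 α-H; C9 α-OTIPS; C7=C8)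
Conditions: (S)-3,3-diphenyl-1-(2-methylphenyl)tetrahydro-1H,3H-pyrrolo[1,2-c][1,3,2]oxazaborole (15 mol %) activated with AlBr3 (12 mol %), 8 (2 equiv), CH2Cl2, −78 to −40 °C
Reagents that add atoms: none
Why: The oxazaborolidinium Lewis acid binds the formyl group of 6, and diene 8 adds in a concerted, asynchronous normal-demand [4+2] cycloaddition in which C6 (largest HOMO coefficient, remote from the siloxy donor) bonds first to the β-carbon C5 and C9 then closes onto the formyl-bearing C10. The closest known reaction type is the chiral oxazaborolidinium-catalysed Diels–Alder reaction of α-substituted enals with siloxydienes. Ring B (C5–C6–C7–C8–C9–C10) closes by intermolecular suprafacial [4+2] cycloaddition, both new bonds forming on one face of the alkene. Because the addition is suprafacial, the (E) geometry of 6 places C4 and C1 trans on ring B, so C5–H and C10–CH3 are trans at the new quaternary C10; the catalyst shields one face of the bound s-trans enal and so sets the absolute configuration of C5 and C10, and the C9 silyloxy centre (endo expected) is inconsequential because C9 later becomes sp2. The step needs regioselectivity (C9 to C10, not C9 to C5), secured by the matched polarisation of the 1-siloxy donor and the formyl acceptor, and chemoselectivity for the enal over the ketone, secured because only the enal is conjugated.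

Step 5
Reactants: 9 cyclohexene adduct
Product: 11 9α-(triisopropylsilyloxy)-11-nordrima-1,7-dien-3-one, via aldol 10 (not isolated)
Conditions: NaOMe, MeOH, rt to 50 °C
Reagents that add atoms: none
Why: Intramolecular aldol condensation of the 1,5-keto aldehyde (the ring-closing half of a Robinson annulation) should close ring A cleanly, because the acetyl methyl is the only enolisable position and the aldehyde sits on quaternary C10; no stereocentre is formed and the trans C5/C10 relationship gives the trans-decalin.

Step 6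
Reactants: 11 9α-(triisopropylsilyloxy)-11-nordrima-1,7-dien-3-one
Product: 12 9α-hydroxy-11-nordrima-1,7-dien-3-one
Conditions: HF·pyridine, THF, 0 °C to rt
Reagents that add atoms: none
Why: Fluoride-mediated Si–O cleavage under acidic conditions avoids an alkoxide at C9 and with it retro-aldol-type opening of the δ-hydroxy enone.

Step 7
Reactants: 12 9α-hydroxy-11-nordrima-1,7-dien-3-one
Product: 13 11-nordrima-1,7-diene-3,9-dione
Conditions: Dess–Martin periodinane, NaHCO3, CH2Cl2, rt
Reagents that add atoms: none
Why: Dess–Martin oxidation of the hindered allylic alcohol should give the ring-B enone and removes the C9 stereocentre.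

Step 8
Reactants: 13 11-nordrima-1,7-diene-3,9-dione
Product: 15 3-oxo-11-nordrima-1,6,8-trien-9-yl triflate, via potassium dienolate 14 (not isolated)
Conditions: KN(SiMe3)2, THF, −78 °C; then PhNTf2, −78 to 0 °C
Reagents that add atoms: N-phenylbis(trifluoromethanesulfonimide), O=S(=O)(N(c1ccccc1)S(=O)(=O)C(F)(F)F)C(F)(F)F
Why: Only the ring-B enone can be deprotonated (at γ-C6), since the ring-A enone is flanked by quaternary C4 and C10, so dienolate formation and O-triflation should fix the C6=C7–C8=C9 diene regiospecifically.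

Step 9
Reactants: 15 3-oxo-11-nordrima-1,6,8-trien-9-yl triflate
Product: 16 3-oxo-11-nordrima-6,8-dien-9-yl triflate
Conditions: [(Ph3P)CuH]6 (0.4 equiv), wet THF/benzene, rt
Reagents that add atoms: none
Why: Copper hydride conjugate reduction is selective for the enone C1=C2 and should leave the dienyl triflate untouched.

Step 10
Reactants: 16 3-oxo-11-nordrima-6,8-dien-9-yl triflate
Product: 17 3β-hydroxy-11-nordrima-6,8-dien-9-yl triflate
Conditions: NaBH4, MeOH, 0 °C
Reagents that add atoms: none
Why: Borohydride reduction of a 4,4-dimethyl-3-ketone in a trans-decalin delivers hydride axially from the α face, away from the 4β- and 10β-methyls, and should give the equatorial 3β-alcohol.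

Step 11
Reactants: 18 ethyl acetoacetate; 19 geranyl bromide
Product: 21 ethyl (6E)-7,11-dimethyl-3-oxododeca-6,10-dienoate, via dianion 20 (not isolated)
Conditions: NaH, THF, 0 °C; n-BuLi, 0 °C; then 19, 0 °C to rt; aq. HCl
Reagents that add atoms: none
Why: γ-Alkylation of the acetoacetate dianion by the allylic bromide (SN2) is the standard entry to γ-alkylated β-keto esters.

Step 12
Reactants: 21 ethyl (6E)-7,11-dimethyl-3-oxododeca-6,10-dienoate
Product: 22 ethyl (2Z,6E)-7,11-dimethyl-3-(trifluoromethylsulfonyloxy)dodeca-2,6,10-trienoate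
Conditions: Tf2O, saturated aq. LiOH, hexanes, 5 °C
Reagents that add atoms: triflic anhydride, O=S(=O)(OS(=O)(=O)C(F)(F)F)C(F)(F)F
Why: O-triflation of the lithium-chelated enolate of a β-keto ester should give the (Z)-enol triflate.

Step 13
Reactants: 22 ethyl (2Z,6E)-7,11-dimethyl-3-(trifluoromethylsulfonyloxy)dodeca-2,6,10-trienoate; 23 (trimethylsilyl)methylmagnesium chloride
Product: 24 ethyl (2Z,6E)-7,11-dimethyl-3-[(trimethylsilyl)methyl]dodeca-2,6,10-trienoate
Conditions: Pd(PPh3)4 (5 mol %), THF, 0 °C to rt
Reagents that add atoms: none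
Why: Kumada coupling of the enol triflate proceeds with retention of alkene geometry, placing C13 trans to C16 in the allylsilane; the silylmethyl Grignard reagent is too hindered to attack the ester.

Step 14
Reactants: 24 ethyl (2Z,6E)-7,11-dimethyl-3-[(trimethylsilyl)methyl]dodeca-2,6,10-trienoate
Product: 25 ethyl (2Z)-5-{(2S,3S)-3-[2-((2S)-3,3-dimethyloxiran-2-yl)ethyl]-3-methyloxiran-2-yl}-3-[(trimethylsilyl)methyl]pent-2-enoate
Conditions: L-fructose-derived Shi ketone (enantiomer of the usual D-fructose catalyst; 0.6 equiv), Oxone (2KHSO5·KHSO4·K2SO4), K2CO3, Bu4NHSO4, Na2B4O7 buffer, MeCN/dimethoxymethane, 0 °C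
Reagents that add atoms: potassium peroxymonosulfate, [K+].[O-]S(=O)(=O)OO
Why: Shi asymmetric epoxidation oxidises the two electron-rich trisubstituted alkenes but not the ester-conjugated one, and the catalyst enantiomer sets the (18S,19S) and (22S) epoxides.

Step 15
Reactants: 25 bis-epoxy ester
Product: 26 (2Z)-5-{(2S,3S)-3-[2-((2S)-3,3-dimethyloxiran-2-yl)ethyl]-3-methyloxiran-2-yl}-3-[(trimethylsilyl)methyl]pent-2-en-1-ol
Conditions: i-Bu2AlH (2.2 equiv), CH2Cl2, −78 °C; aq. potassium sodium tartrate
Reagents that add atoms: none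
Why: Aluminium hydride 1,2-reduction of the enoate at −78 °C gives the allylic alcohol and should spare the trisubstituted epoxides, restoring full nucleophilicity to the allylsilane.

Step 16
Reactants: 26 bis-epoxy allylsilane alcohol
Product: 29 6α-(hydroxymethyl)-2,2,5a-trimethyl-7-methylidene-decahydro-1-benzoxepin-3-ol (trans-fused; 5a-CH3 α; 9a-H β; 3S), via silyl ether 27 (not isolated), via bicyclic bis-silyl ether 28 (not isolated)
Conditions: Me3SiOTf (2.5 equiv), 2,6-di-tert-butyl-4-methylpyridine, CH2Cl2, −78 °C; then K2CO3, MeOH, rt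
Reagents that add atoms: none
Why: In this Lewis acid-promoted tandem oxa-/carbacyclisation (epoxide-opening cascade ended by an allylsilane, SE2'), the internal epoxide oxygen opens the silyl-activated terminal epoxide at tertiary C23 (seven-membered ring, endo), and C14 then opens the resulting epoxonium at tertiary C19 with inversion through a chair transition state with loss of silicon, so C18 is retained from the epoxide, C19 is inverted to the trans ring fusion, and C13 sits equatorial at C14 because of the alkene geometry.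

Step 17
Reactants: 29 methylidene diol
Product: 30 6α-(hydroxymethyl)-2,2,5a,7α-tetramethyl-decahydro-1-benzoxepin-3-ol
Conditions: H2 (1 atm), PtO2, EtOAc, rt
Reagents that add atoms: none
Why: Heterogeneous hydrogenation should deliver hydrogen to the exocyclic alkene from the β face, opposite the axial C19 methyl (1,3-diaxial to C15), giving the kinetically formed axial 15α-methyl.

Step 18
Reactants: 30 saturated diol
Product: 31 2,2,5a,7α-tetramethyl-3-oxo-decahydro-1-benzoxepine-6α-carbaldehyde
Conditions: Dess–Martin periodinane (2.5 equiv), NaHCO3, CH2Cl2, rt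
Reagents that add atoms: none
Why: Dess–Martin oxidation converts both alcohols under non-basic conditions that should not epimerise C14 next to the new aldehyde.

Step 19
Reactants: 31 keto aldehyde; 32 methyltriphenylphosphonium bromide
Product: 34 6α-ethenyl-2,2,5a,7α-tetramethyl-octahydro-1-benzoxepin-3(2H)-one, via methylidene ylide 33 (not isolated)
Conditions: 32 (1.1 equiv), KN(SiMe3)2 (1.05 equiv), THF, 0 °C; then 31, −78 to 0 °C
Reagents that add atoms: none
Why: Wittig methylenation with one equivalent of ylide at low temperature should take the aldehyde in preference to the hindered α-alkoxy ketone, without epimerising C14.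

Step 20
Reactants: 34 vinyl ketone; 17 3β-hydroxy-11-nordrima-6,8-dien-9-yl triflate
Product: 36 target compound CNP0106412.1, via alkylborane 35 (not isolated)
Conditions: 9-BBN (1.1 equiv), THF, 0 °C to rt; then 17, PdCl2(dppf) (dppf = 1,1'-bis(diphenylphosphino)ferrocene; 10 mol %), AsPh3, Cs2CO3, DMF/THF/H2O, rt to 50 °C
Reagents that add atoms: none
Why: Anti-Markovnikov hydroboration of the vinyl group (much faster than reduction of the hindered ketone) followed by B-alkyl Suzuki–Miyaura coupling with the dienyl triflate forms C9–C12 without touching any stereocentre, the free C3 hydroxyl and the ketone being tolerated.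

Compound list
1 | 4-(2-methylprop-1-en-1-yl)morpholine | CC(C)=CN1CCOCC1 | starting material
2 | acetyl chloride | CC(=O)Cl | starting material
3 | 4-(2,2-dimethyl-3-oxobutylidene)morpholin-4-ium chloride | CC(=O)C(C)(C)C=[N+]1CCOCC1.[Cl-] | intermediate
4 | 2,2-dimethyl-3-oxobutanal | CC(=O)C(C)(C)C=O | intermediate
5 | 2-(triphenylphosphoranylidene)propanal | CC(C=O)=P(c1ccccc1)(c1ccccc1)c1ccccc1 | starting material
6 | (2E)-2,4,4-trimethyl-5-oxohex-2-enal | CC(=O)C(C)(C)/C=C(\C)C=O | intermediate
7 | (2E)-2-methylbut-2-enal (tiglic aldehyde) | C/C=C(\C)C=O | starting material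
8 | (1E)-2-methyl-1-(triisopropylsilyloxy)buta-1,3-diene | C=C/C(C)=C/O[Si](C(C)C)(C(C)C)C(C)C | intermediate
9 | Diels–Alder adduct: 1-formyl-1,3-dimethyl-6-(2-methyl-3-oxobutan-2-yl)-2-(triisopropylsilyloxy)cyclohex-3-ene (C10 β-CH3/α-CHO, C5 α-H, C9 α-OTIPS) | O=C[C@]1(C)[C@H](O[Si](C(C)C)(C(C)C)C(C)C)C(C)=CC[C@H]1C(C)(C)C(C)=O | intermediate
10 | aldol: 1-hydroxy-9α-(triisopropylsilyloxy)-11-nordrim-7-en-3-one (either C1 epimer) | C[C@]12C(O)CC(=O)C(C)(C)[C@@H]1CC=C(C)[C@H]2O[Si](C(C)C)(C(C)C)C(C)C | intermediate
11 | 9α-(triisopropylsilyloxy)-11-nordrima-1,7-dien-3-one (5α-H, 10β-CH3) | C[C@]12C=CC(=O)C(C)(C)[C@@H]1CC=C(C)[C@H]2O[Si](C(C)C)(C(C)C)C(C)C | intermediate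
12 | 9α-hydroxy-11-nordrima-1,7-dien-3-one | C[C@]12C=CC(=O)C(C)(C)[C@@H]1CC=C(C)[C@H]2O | intermediate
13 | 11-nordrima-1,7-diene-3,9-dione | C[C@]12C=CC(=O)C(C)(C)[C@@H]1CC=C(C)C2=O | intermediate
14 | potassium dienolate of 13 (O9, C6=C7, C8=C9) | C[C@]12C=CC(=O)C(C)(C)[C@@H]1C=CC(C)=C2[O-].[K+] | intermediate
15 | 3-oxo-11-nordrima-1,6,8-trien-9-yl triflate | C[C@]12C=CC(=O)C(C)(C)[C@@H]1C=CC(C)=C2OS(=O)(=O)C(F)(F)F | intermediate
16 | 3-oxo-11-nordrima-6,8-dien-9-yl triflate | C[C@]12CCC(=O)C(C)(C)[C@@H]1C=CC(C)=C2OS(=O)(=O)C(F)(F)F | intermediate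
17 | 3β-hydroxy-11-nordrima-6,8-dien-9-yl triflate | C[C@]12CC[C@H](O)C(C)(C)[C@@H]1C=CC(C)=C2OS(=O)(=O)C(F)(F)F | intermediate
18 | ethyl acetoacetate | CCOC(=O)CC(C)=O | starting material
19 | geranyl bromide | CC(C)=CCC/C(C)=C/CBr | starting material
20 | ethyl acetoacetate dianion (sodium lithium salt) | CCOC([O-])=CC([O-])=C.[Na+].[Li+] | intermediate
21 | ethyl (6E)-7,11-dimethyl-3-oxododeca-6,10-dienoate | CCOC(=O)CC(=O)CC/C=C(\C)CCC=C(C)C | intermediate
22 | ethyl (2Z,6E)-7,11-dimethyl-3-(trifluoromethylsulfonyloxy)dodeca-2,6,10-trienoate | CCOC(=O)/C=C(\OS(=O)(=O)C(F)(F)F)CC/C=C(\C)CCC=C(C)C | intermediate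
23 | (trimethylsilyl)methylmagnesium chloride | C[Si](C)(C)C[Mg]Cl | starting material
24 | ethyl (2Z,6E)-7,11-dimethyl-3-[(trimethylsilyl)methyl]dodeca-2,6,10-trienoate | CCOC(=O)/C=C(\C[Si](C)(C)C)CC/C=C(\C)CCC=C(C)C | intermediate
25 | bis-epoxy ester, (18S,19S,22S) | CCOC(=O)/C=C(\C[Si](C)(C)C)CC[C@@H]1O[C@@]1(C)CC[C@@H]1OC1(C)C | intermediate
26 | bis-epoxy allylsilane alcohol, (18S,19S,22S) | OC/C=C(\C[Si](C)(C)C)CC[C@@H]1O[C@@]1(C)CC[C@@H]1OC1(C)C | intermediate
27 | trimethylsilyl ether of 26 | C[Si](C)(C)OC/C=C(\C[Si](C)(C)C)CC[C@@H]1O[C@@]1(C)CC[C@@H]1OC1(C)C | intermediate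
28 | bis(trimethylsilyl) ether of 29 | C[Si](C)(C)OC[C@@H]1C(=C)CC[C@@H]2OC(C)(C)[C@@H](O[Si](C)(C)C)CC[C@]21C | intermediate
29 | 6α-(hydroxymethyl)-2,2,5a-trimethyl-7-methylidene-decahydro-1-benzoxepin-3-ol (trans-fused, 5a-CH3 α, 9a-H β, 3S) | OC[C@@H]1C(=C)CC[C@@H]2OC(C)(C)[C@@H](O)CC[C@]21C | intermediate
30 | 6α-(hydroxymethyl)-2,2,5a,7α-tetramethyl-decahydro-1-benzoxepin-3-ol | OC[C@@H]1[C@H](C)CC[C@@H]2OC(C)(C)[C@@H](O)CC[C@]21C | intermediate
31 | 2,2,5a,7α-tetramethyl-3-oxo-decahydro-1-benzoxepine-6α-carbaldehyde | O=C[C@@H]1[C@H](C)CC[C@@H]2OC(C)(C)C(=O)CC[C@]21C | intermediate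
32 | methyltriphenylphosphonium bromide | C[P+](c1ccccc1)(c1ccccc1)c1ccccc1.[Br-] | starting material
33 | methylidenetriphenylphosphorane | C=P(c1ccccc1)(c1ccccc1)c1ccccc1 | intermediate
34 | 6α-ethenyl-2,2,5a,7α-tetramethyl-octahydro-1-benzoxepin-3(2H)-one (trans-fused; 5a-CH3, vinyl and 7-CH3 all α; 9a-H β) | C=C[C@@H]1[C@H](C)CC[C@@H]2OC(C)(C)C(=O)CC[C@]21C | intermediate
35 | B-alkyl-9-borabicyclo[3.3.1]nonane from 34 (boron on C12) | C1CC2CCCC(C1)B2CC[C@@H]1[C@H](C)CC[C@@H]2OC(C)(C)C(=O)CC[C@]21C | intermediate
36 | CNP0106412.1 | CC1=C(CC[C@@H]2[C@H](C)CC[C@@H]3OC(C)(C)C(=O)CC[C@]32C)[C@@]2(C)CC[C@H](O)C(C)(C)[C@@H]2C=C1 | target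

Total step count: 20. Longest linear sequence: 10 steps (steps 1, 2, 4–10 and 20; the right-half branch, steps 11–19 and 20, is equally long).

Steps most likely to fail

Step 4. The cycloaddition of a β-quaternary, α-methyl enal may suffer from poor enantiofacial discrimination, or the Lewis acid may divert the siloxydiene into Mukaiyama-type 1,2- or 1,4-addition instead of ring closure. The fallback moves stereocontrol from the catalyst to an auxiliary on the diene. It sets out from 7 and 6. The potassium dienolate of 7 (t-BuOK, THF, −78 °C) is O-acylated with (S)-O-methylmandeloyl chloride to give (1E)-2-methylbuta-1,3-dien-1-yl (2S)-2-methoxy-2-phenylacetate F1. Its BF3·OEt2-promoted (or thermal) Diels–Alder reaction with 6 forms the same two bonds, the phenyl ring of the auxiliary shielding one face of the diene, and should give the mandelate adduct F2; minor diastereomers would be removed by chromatography. Amine–acid catalysed aldol condensation (pyrrolidine, AcOH, toluene, 60 °C) keeps the ester and should give the enone mandelate F3. Methanolysis (K2CO3, MeOH, 0 °C) comes back to the route at 12.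

Step 16. The cascade may stop after the oxacyclisation or end by elimination, or the free (silylated) allylic oxygen may ionise or trap the epoxonium ion before the carbocycle closes. The fallback postpones the ester reduction so that the terminating nucleophile carries no hydroxyl or ionisable allylic oxygen. It sets out from 25. The bis-epoxy γ-silyl enoate is cyclised directly (Me3SiOTf, 2,6-di-tert-butyl-4-methylpyridine, CH2Cl2, −78 °C), the α-carbon of the enoate attacking C19 as a silyl dienolate equivalent, to give the bicyclic β,γ-unsaturated ester F4 (ethyl 2,2,5a-trimethyl-7-methylidene-3-(trimethylsilyloxy)decahydro-1-benzoxepine-6α-carboxylate). LiAlH4 (THF, 0 °C) with acidic work-up reduces the ester and frees the C22 hydroxyl, coming back to the route at 29.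

Step 20. Oxidative addition and transmetalation at the doubly flanked C9 triflate may be slow, so that protodeboronation or β-hydride elimination of the alkyl partner wins. The fallback replaces the borane by an organozinc reagent. It sets out from 34. Hydroboration–oxidation (9-BBN, THF; then NaBO3·4H2O) should give the primary alcohol F5 (6α-(2-hydroxyethyl) ketone), and I2, PPh3, imidazole (CH2Cl2, 0 °C) the primary iodide F6. Zinc insertion (Zn dust, LiCl, THF, 40 °C) gives the alkylzinc iodide F7, which tolerates the ketone. Negishi coupling with 17 (Pd(OAc)2, 2-dicyclohexylphosphino-2',6'-dimethoxybiphenyl, THF/N-methylpyrrolidone, rt to 50 °C) comes back to the route at 36.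

Further compounds
F1 | step 4 | (1E)-2-methylbuta-1,3-dien-1-yl (2S)-2-methoxy-2-phenylacetate | C=C/C(C)=C/OC(=O)[C@@H](OC)c1ccccc1
F2 | step 4 | mandelate Diels–Alder adduct (as 9 with the (2S)-2-methoxy-2-phenylacetoxy group on C9) | O=C[C@]1(C)[C@H](OC(=O)[C@@H](OC)c2ccccc2)C(C)=CC[C@H]1C(C)(C)C(C)=O
F3 | step 4 | 3-oxo-11-nordrima-1,7-dien-9α-yl (2S)-2-methoxy-2-phenylacetate | C[C@]12C=CC(=O)C(C)(C)[C@@H]1CC=C(C)[C@H]2OC(=O)[C@@H](OC)c1ccccc1
F4 | step 16 | ethyl 2,2,5a-trimethyl-7-methylidene-3-(trimethylsilyloxy)decahydro-1-benzoxepine-6α-carboxylate | CCOC(=O)[C@@H]1C(=C)CC[C@@H]2OC(C)(C)[C@@H](O[Si](C)(C)C)CC[C@]21C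
F5 | step 20 | 6α-(2-hydroxyethyl)-2,2,5a,7α-tetramethyl-octahydro-1-benzoxepin-3(2H)-one | OCC[C@@H]1[C@H](C)CC[C@@H]2OC(C)(C)C(=O)CC[C@]21C
F6 | step 20 | 6α-(2-iodoethyl)-2,2,5a,7α-tetramethyl-octahydro-1-benzoxepin-3(2H)-one | ICC[C@@H]1[C@H](C)CC[C@@H]2OC(C)(C)C(=O)CC[C@]21C
F7 | step 20 | alkylzinc iodide from F6 | I[Zn]CC[C@@H]1[C@H](C)CC[C@@H]2OC(C)(C)C(=O)CC[C@]21C
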